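**Plan**

1. Retrosynthesis (carotenoid locants: ring C1–C6, ring oxygen on C5 and C8, chain C7–C15 then C15′–C12′): cut C11=C12 (Wittig, C15 phosphonium salt + C10 dialdehyde), then the O–C8 bond of the dihydrofuran (back to an α-hydroxyallene C5(OH)–C6=C7=C8), then the allene (back to a C5–C6 oxirane carrying a C7≡C8 alkyne), then C8–C9 (Sonogashira) and C6–C7.
2. Forward: the carbocycle is bought as (4R,6R)-actinol; enol triflate, carbonylation, reduction, Sharpless epoxidation and homologation give the ethynyl oxirane; coupling with an (E)-iodobutenyl ether and SN2′ hydride delivery give the allene; gold-catalysed cycloisomerisation then closes the dihydrofuran, the last ring; desilylation, Wittig chain extension and reduction finish the route.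
3. Enabling feature: the tertiary C5 hydroxyl sits next to C6, the ring terminus of the exocyclic allene C6=C7=C8. The C7=C8 π-bond lies in the plane of C1, C5 and C6, so oxygen can bond to C8 only within that plane; this closes the ring O–C5–C6–C7–C8 (5-endo), turns the allene axis into the C8 centre and leaves C6=C7 in the ring.
4. Stereochemistry: C3 from actinol; C5 (and the temporary C6 centre) from the Sharpless epoxidation, reagent-controlled and anti to the C3 oxygen; the allene axis from anti SN2′ hydride delivery; C8 from axis-to-centre transfer; C9=C10 from syn hydrozirconation; C13=C14, C15=C15′ and C14′=C13′ from the all-E dialdehyde; C11=C12 from the Wittig step with thermal equilibration.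
5. Helpers: the oxirane (temporary ring) and the alkyne (temporary oxidation level) are consumed on the way to the allene; the two silyl ethers are removed together right after the key step.

Key step: step 12

Remark: (4R,6R)-actinol, but-2-yn-1-ol and (2E,4E,6E)-2,7-dimethylocta-2,4,6-trienedial are taken as purchasable.

**Route**

Step 1
Reactants: 1 (4R,6R)-4-hydroxy-2,2,6-trimethylcyclohexan-1-one ((4R,6R)-actinol)
Product: 2 (4R,6R)-4-(tert-butyldimethylsilyloxy)-2,2,6-trimethylcyclohexan-1-one
Conditions: TBSCl, imidazole, DMF, rt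
Reagents that add atoms: tert-butyldimethylsilyl chloride, CC(C)(C)[Si](C)(C)Cl
Why: Silyl ether formation masks the secondary alcohol for the enolate, oxidation and hydride steps that follow and touches no stereocentre.

Step 2
Reactants: 2 (4R,6R)-4-(tert-butyldimethylsilyloxy)-2,2,6-trimethylcyclohexan-1-one
Product: 4 (4R)-4-(tert-butyldimethylsilyloxy)-2,6,6-trimethylcyclohex-1-en-1-yl trifluoromethanesulfonate, via lithium enolate 3 (not isolated)
Conditions: LiN(iPr)2, THF, −78 °C; then PhNTf2, −78 °C → rt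
Reagents that add atoms: N-phenylbis(trifluoromethanesulfonimide), O=S(=O)(N(c1ccccc1)S(=O)(=O)C(F)(F)F)C(F)(F)F; lithium diisopropylamide, [Li+].CC(C)[N-]C(C)C (lithium of 3 only)
Why: The ketone can enolise only toward the methyl-bearing α-carbon because the other α-carbon is quaternary, so enolate O-sulfonylation (enol triflate formation) should give one regioisomer and erases the methine centre on purpose.

Step 3
Reactants: 4 (4R)-4-(tert-butyldimethylsilyloxy)-2,6,6-trimethylcyclohex-1-en-1-yl trifluoromethanesulfonate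
Product: 5 methyl (4R)-4-(tert-butyldimethylsilyloxy)-2,6,6-trimethylcyclohex-1-ene-1-carboxylate
Conditions: Pd(OAc)2 (5 mol%), PPh3 (10 mol%), CO (1 atm), MeOH, Et3N, DMF, 60 °C
Reagents that add atoms: carbon monoxide, [C-]#[O+]; methanol, CO
Why: Palladium-catalysed alkoxycarbonylation of an alkenyl triflate (oxidative addition, CO insertion, methanolysis) installs C7 at the ester oxidation level.

Step 4
Reactants: 5 methyl (4R)-4-(tert-butyldimethylsilyloxy)-2,6,6-trimethylcyclohex-1-ene-1-carboxylate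
Product: 6 [(4R)-4-(tert-butyldimethylsilyloxy)-2,6,6-trimethylcyclohex-1-en-1-yl]methanol
Conditions: iBu2AlH, CH2Cl2, −78 °C → 0 °C; aqueous potassium sodium tartrate work-up
Reagents that add atoms: none
Why: 1,2-Reduction of the α,β-unsaturated ester by an aluminium hydride gives the primary allylic alcohol that directs the next step.

Step 5
Reactants: 6 [(4R)-4-(tert-butyldimethylsilyloxy)-2,6,6-trimethylcyclohex-1-en-1-yl]methanol
Product: 7 [(1R,4S,6R)-4-(tert-butyldimethylsilyloxy)-2,2,6-trimethyl-7-oxabicyclo[4.1.0]heptan-1-yl]methanol (oxirane oxygen anti to the silyloxy group)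
Conditions: Ti(OiPr)4 (20 mol%), D-(−)-diethyl tartrate (24 mol%), tBuOOH, 4 Å MS, CH2Cl2, −20 °C
Reagents that add atoms: tert-butyl hydroperoxide, CC(C)(C)OO
Why: Sharpless asymmetric epoxidation with D-(−)-diethyl tartrate should deliver the peroxide oxygen to the ring face opposite the C3 silyloxy group under reagent control, which sets C5 (R, kept to the end) and the temporary C6 centre.

Step 6
Reactants: 7 [(1R,4S,6R)-4-(tert-butyldimethylsilyloxy)-2,2,6-trimethyl-7-oxabicyclo[4.1.0]heptan-1-yl]methanol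
Product: 8 (1S,4S,6R)-4-(tert-butyldimethylsilyloxy)-2,2,6-trimethyl-7-oxabicyclo[4.1.0]heptane-1-carbaldehyde
Conditions: nPr4N[RuO4] (5 mol%), N-methylmorpholine N-oxide, 4 Å MS, CH2Cl2, rt
Reagents that add atoms: none
Why: Ley–Griffith oxidation converts the primary alcohol into the aldehyde under non-acidic conditions that spare the oxirane and the silyl ether, and the quaternary α-carbon cannot epimerise.

Step 7
Reactants: 8 (1S,4S,6R)-4-(tert-butyldimethylsilyloxy)-2,2,6-trimethyl-7-oxabicyclo[4.1.0]heptane-1-carbaldehyde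
Product: 9 (1R,4S,6R)-4-(tert-butyldimethylsilyloxy)-1-ethynyl-2,2,6-trimethyl-7-oxabicyclo[4.1.0]heptane
Conditions: dimethyl (1-diazo-2-oxopropyl)phosphonate, K2CO3, MeOH, 0 °C → rt
Reagents that add atoms: dimethyl (1-diazo-2-oxopropyl)phosphonate, COP(=O)(OC)C(=[N+]=[N-])C(C)=O
Why: Seyferth–Gilbert homologation with the Ohira–Bestmann reagent turns the non-enolisable aldehyde into the terminal alkyne (C8) under mild base.

Step 8
Reactants: 10 but-2-yn-1-ol
Product: 11 tert-butyl(but-2-yn-1-yloxy)dimethylsilane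
Conditions: TBSCl, imidazole, CH2Cl2, rt
Reagents that add atoms: tert-butyldimethylsilyl chloride, CC(C)(C)[Si](C)(C)Cl
Why: Silyl ether formation protects the future C11 hydroxyl with the same group as C3–OH so that both can be removed in one operation.

Step 9
Reactants: 11 tert-butyl(but-2-yn-1-yloxy)dimethylsilane
Product: 13 tert-butyl{[(2E)-3-iodobut-2-en-1-yl]oxy}dimethylsilane, via alkenylzirconium chloride 12 (not isolated)
Conditions: Cp2Zr(H)Cl (excess), THF, 50 °C; then I2, 0 °C
Reagents that add atoms: iodine, II; chlorobis(cyclopentadienyl)hydridozirconium, [H][Zr](Cl)(C1C=CC=C1)C1C=CC=C1 (zirconium of 12 only)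
Why: Hydrozirconation adds Zr–H syn, zirconium should settle on the less hindered methyl-bearing carbon under equilibration with excess reagent, and iodinolysis with retention gives the (E)-alkenyl iodide that fixes the C9=C10 geometry.

Step 10
Reactants: 9 (1R,4S,6R)-4-(tert-butyldimethylsilyloxy)-1-ethynyl-2,2,6-trimethyl-7-oxabicyclo[4.1.0]heptane; 13 tert-butyl{[(2E)-3-iodobut-2-en-1-yl]oxy}dimethylsilane
Product: 14 tert-butyl{[(2E)-5-[(1R,4S,6R)-4-(tert-butyldimethylsilyloxy)-2,2,6-trimethyl-7-oxabicyclo[4.1.0]heptan-1-yl]-3-methylpent-2-en-4-yn-1-yl]oxy}dimethylsilane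
Conditions: Pd(PPh3)4 (5 mol%), CuI (10 mol%), iPr2NH, THF, rt
Reagents that add atoms: none
Why: Sonogashira coupling of the terminal alkyne with the alkenyl iodide forms C8–C9 with retention of alkene geometry and should leave the propargylic oxirane untouched at room temperature.

Step 11
Reactants: 14 the epoxy enyne of step 10
Product: 15 (1R,5S)-5-(tert-butyldimethylsilyloxy)-2-[(3E)-5-(tert-butyldimethylsilyloxy)-3-methylpenta-1,3-dien-1-ylidene]-1,3,3-trimethylcyclohexan-1-ol, allene axis S (carotenoid locants 3S,5R,6S; H-8 on the face that the oxirane oxygen did not occupy)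
Conditions: [1,3-bis(2,6-diisopropylphenyl)imidazol-2-ylidene]CuCl (5 mol%), NaOtBu (10 mol%), MeSiH(OEt)2, tBuOH, toluene, 0 °C
Reagents that add atoms: none
Why: In this CuH-catalysed SN2′ reduction of a propargylic oxirane, syn-hydrocupration places H on C8 and Cu on C7 on the side away from the C6–O bond and anti β-alkoxide elimination then converts the C6 centre into the allene axis (centre-to-axis chirality transfer) while the C5 carbinol keeps its configuration.

Step 12
Reactants: 15 the α-hydroxyallene of step 11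
Product: 16 tert-butyl{[(2R,6S,7aR)-2-[(2E)-4-(tert-butyldimethylsilyloxy)but-2-en-2-yl]-4,4,7a-trimethyl-2,4,5,6,7,7a-hexahydro-1-benzofuran-6-yl]oxy}dimethylsilane
Conditions: Ph3PAuNTf2 (2 mol%), THF, −20 °C → 0 °C; then Et3N
Reagents that add atoms: none
Why: Monovalent gold binds the C7=C8 π-bond of the allene, whose lobes lie in the plane of C1, C5 and C6, on the side away from C5, and the C5 hydroxyl adds to C8 from the opposite side (anti-oxyauration) to give a C7 alkenylgold species that is protodeaurated with retention, leaving C6=C7 inside the new ring. The closest known reaction type is the gold- or silver-catalysed cycloisomerisation of α-hydroxyallenes to 2,5-dihydrofurans with axis-to-centre chirality transfer. The dihydrofuran is closed in the 5-endo-trig mode through the O–C8 bond. The new stereocentre C8 is controlled by the allene axis set in step 11: oxygen can arrive only in the C1–C5–C6 plane, so H-8 and C9 keep their sides and C9 ends cis to C4 and trans to the C5 methyl group, which is 8R for the 5R carbinol. The step needs ring closure to outrun loss of the axial information through a gold-stabilised allyl cation and carbocyclisation of the vinylallene; the 1,2-relationship of hydroxyl and allene, the low temperature, the donor solvent and the weakly coordinating counter-ion should secure this, and the two silyl ethers keep every other oxygen out of play.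

Step 13
Reactants: 16 the bis-silylated dihydrofuran of step 12
Product: 17 (2R,6S,7aR)-2-[(2E)-4-hydroxybut-2-en-2-yl]-4,4,7a-trimethyl-2,4,5,6,7,7a-hexahydro-1-benzofuran-6-ol
Conditions: Bu4NF, THF, 0 °C → rt
Reagents that add atoms: none
Why: Fluoride-mediated desilylation removes both silyl ethers under basic, non-ionising conditions, so the doubly allylic C8–O bond should not open.

Step 14
Reactants: 17 the dihydrofuran diol of step 13
Product: 19 {(2E)-3-[(2R,6S,7aR)-6-hydroxy-4,4,7a-trimethyl-2,4,5,6,7,7a-hexahydro-1-benzofuran-2-yl]but-2-en-1-yl}triphenylphosphonium bromide, via allylic bromide 18 (not isolated)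
Conditions: NBS/Me2S (premixed), CH2Cl2, −20 °C → 0 °C; then PPh3, rt
Reagents that add atoms: N-bromosuccinimide, O=C1CCC(=O)N1Br; triphenylphosphine, c1ccc(cc1)P(c1ccccc1)c1ccccc1
Why: Corey–Kim halogenation should convert only the allylic primary alcohol into the bromide (the saturated secondary alcohol is not substituted under these conditions) and SN2 quaternisation with triphenylphosphine gives the Wittig salt without protic acid that could ionise C8–O.

Step 15
Reactants: 19 the phosphonium bromide of step 14; 20 (2E,4E,6E)-2,7-dimethylocta-2,4,6-trienedial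
Product: 21 (2E,4E,6E,8E,10E)-11-[(2R,6S,7aR)-6-hydroxy-4,4,7a-trimethyl-2,4,5,6,7,7a-hexahydro-1-benzofuran-2-yl]-2,7-dimethyldodeca-2,4,6,8,10-pentaenal
Conditions: 20 (excess), NaOMe, MeOH/CH2Cl2, 0 °C → rt; then n-heptane, 80 °C
Reagents that add atoms: none
Why: Wittig olefination of the semistabilised allylic ylide with one aldehyde group of the symmetrical dialdehyde forms C11=C12, and the hindered Z isomer of this bond should equilibrate to E on warming.

Step 16
Reactants: 21 the C25 pentaenal of step 15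
Product: 22 (2E,4E,6E,8E,10E)-11-[(2R,6S,7aR)-6-hydroxy-4,4,7a-trimethyl-2,4,5,6,7,7a-hexahydro-1-benzofuran-2-yl]-2,7-dimethyldodeca-2,4,6,8,10-pentaen-1-ol (carotenoid locants 3S,5R,8R; CNP0239155.2)
Conditions: NaBH4, MeOH/THF, 0 °C
Reagents that add atoms: none
Why: Borohydride 1,2-reduction of the polyenal gives the primary allylic alcohol without touching the polyene, the dihydrofuran or any stereocentre.

**Compound list**

1 | (4R,6R)-4-hydroxy-2,2,6-trimethylcyclohexan-1-one | O=C1C(C)(C)C[C@H](O)C[C@H]1C | starting material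
2 | (4R,6R)-4-(tert-butyldimethylsilyloxy)-2,2,6-trimethylcyclohexan-1-one | O=C1C(C)(C)C[C@H](O[Si](C)(C)C(C)(C)C)C[C@H]1C | intermediate
3 | lithium (4R)-4-(tert-butyldimethylsilyloxy)-2,6,6-trimethylcyclohex-1-en-1-olate | CC1=C(O[Li])C(C)(C)C[C@H](O[Si](C)(C)C(C)(C)C)C1 | intermediate (not isolated)
4 | (4R)-4-(tert-butyldimethylsilyloxy)-2,6,6-trimethylcyclohex-1-en-1-yl trifluoromethanesulfonate | CC1=C(OS(=O)(=O)C(F)(F)F)C(C)(C)C[C@H](O[Si](C)(C)C(C)(C)C)C1 | intermediate
5 | methyl (4R)-4-(tert-butyldimethylsilyloxy)-2,6,6-trimethylcyclohex-1-ene-1-carboxylate | CC1=C(C(=O)OC)C(C)(C)C[C@H](O[Si](C)(C)C(C)(C)C)C1 | intermediate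
6 | [(4R)-4-(tert-butyldimethylsilyloxy)-2,6,6-trimethylcyclohex-1-en-1-yl]methanol | CC1=C(CO)C(C)(C)C[C@H](O[Si](C)(C)C(C)(C)C)C1 | intermediate
7 | [(1R,4S,6R)-4-(tert-butyldimethylsilyloxy)-2,2,6-trimethyl-7-oxabicyclo[4.1.0]heptan-1-yl]methanol | OC[C@]12C(C)(C)C[C@H](O[Si](C)(C)C(C)(C)C)C[C@@]1(C)O2 | intermediate
8 | (1S,4S,6R)-4-(tert-butyldimethylsilyloxy)-2,2,6-trimethyl-7-oxabicyclo[4.1.0]heptane-1-carbaldehyde | O=C[C@]12C(C)(C)C[C@H](O[Si](C)(C)C(C)(C)C)C[C@@]1(C)O2 | intermediate
9 | (1R,4S,6R)-4-(tert-butyldimethylsilyloxy)-1-ethynyl-2,2,6-trimethyl-7-oxabicyclo[4.1.0]heptane | C#C[C@]12C(C)(C)C[C@H](O[Si](C)(C)C(C)(C)C)C[C@@]1(C)O2 | intermediate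
10 | but-2-yn-1-ol | CC#CCO | starting material
11 | tert-butyl(but-2-yn-1-yloxy)dimethylsilane | CC#CCO[Si](C)(C)C(C)(C)C | intermediate
12 | chlorobis(η5-cyclopentadienyl)[(2E)-4-(tert-butyldimethylsilyloxy)but-2-en-2-yl]zirconium | C/C(=C\CO[Si](C)(C)C(C)(C)C)[Zr](Cl)(C1C=CC=C1)C1C=CC=C1 | intermediate (not isolated)
13 | tert-butyl{[(2E)-3-iodobut-2-en-1-yl]oxy}dimethylsilane | C/C(I)=C\CO[Si](C)(C)C(C)(C)C | intermediate
14 | tert-butyl{[(2E)-5-[(1R,4S,6R)-4-(tert-butyldimethylsilyloxy)-2,2,6-trimethyl-7-oxabicyclo[4.1.0]heptan-1-yl]-3-methylpent-2-en-4-yn-1-yl]oxy}dimethylsilane | CC(=C\CO[Si](C)(C)C(C)(C)C)/C#C[C@]12C(C)(C)C[C@H](O[Si](C)(C)C(C)(C)C)C[C@@]1(C)O2 | intermediate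
15 | (1R,5S)-5-(tert-butyldimethylsilyloxy)-2-[(3E)-5-(tert-butyldimethylsilyloxy)-3-methylpenta-1,3-dien-1-ylidene]-1,3,3-trimethylcyclohexan-1-ol, allene axis S | CC(=C\CO[Si](C)(C)C(C)(C)C)/C([H])=[C@]=C1C(C)(C)C[C@H](O[Si](C)(C)C(C)(C)C)C[C@@]1(C)O | intermediate
16 | tert-butyl{[(2R,6S,7aR)-2-[(2E)-4-(tert-butyldimethylsilyloxy)but-2-en-2-yl]-4,4,7a-trimethyl-2,4,5,6,7,7a-hexahydro-1-benzofuran-6-yl]oxy}dimethylsilane | CC(=C\CO[Si](C)(C)C(C)(C)C)/[C@H]1C=C2C(C)(C)C[C@H](O[Si](C)(C)C(C)(C)C)C[C@@]2(C)O1 | intermediate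
17 | (2R,6S,7aR)-2-[(2E)-4-hydroxybut-2-en-2-yl]-4,4,7a-trimethyl-2,4,5,6,7,7a-hexahydro-1-benzofuran-6-ol | CC(=C\CO)/[C@H]1C=C2C(C)(C)C[C@H](O)C[C@@]2(C)O1 | intermediate
18 | (2R,6S,7aR)-2-[(2E)-4-bromobut-2-en-2-yl]-4,4,7a-trimethyl-2,4,5,6,7,7a-hexahydro-1-benzofuran-6-ol | CC(=C\CBr)/[C@H]1C=C2C(C)(C)C[C@H](O)C[C@@]2(C)O1 | intermediate (not isolated)
19 | {(2E)-3-[(2R,6S,7aR)-6-hydroxy-4,4,7a-trimethyl-2,4,5,6,7,7a-hexahydro-1-benzofuran-2-yl]but-2-en-1-yl}triphenylphosphonium bromide | CC(=C\C[P+](c1ccccc1)(c1ccccc1)c1ccccc1)/[C@H]1C=C2C(C)(C)C[C@H](O)C[C@@]2(C)O1.[Br-] | intermediate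
20 | (2E,4E,6E)-2,7-dimethylocta-2,4,6-trienedial | O=C/C(C)=C/C=C/C=C(\C)C=O | starting material
21 | (2E,4E,6E,8E,10E)-11-[(2R,6S,7aR)-6-hydroxy-4,4,7a-trimethyl-2,4,5,6,7,7a-hexahydro-1-benzofuran-2-yl]-2,7-dimethyldodeca-2,4,6,8,10-pentaenal | CC(/C=C/C=C(\C)[C@H]1C=C2C(C)(C)C[C@H](O)C[C@@]2(C)O1)=C\C=C\C=C(/C)C=O | intermediate
22 | (2E,4E,6E,8E,10E)-11-[(2R,6S,7aR)-6-hydroxy-4,4,7a-trimethyl-2,4,5,6,7,7a-hexahydro-1-benzofuran-2-yl]-2,7-dimethyldodeca-2,4,6,8,10-pentaen-1-ol | CC(/C=C/C=C(\C)[C@H]1C=C2C(C)(C)C[C@H](O)C[C@@]2(C)O1)=C\C=C\C=C(/C)CO | target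

**Step count and risks**

Total steps: 16. Longest linear sequence: 14 (steps 1–7 and 10–16); steps 8–9 make the alkenyl iodide.

Risk 1, step 12. Reversible gold-induced ionisation of the vinyl-substituted allene could scramble the axis before the C–O bond forms, or the vinylallene could undergo carbocyclisation; either would give poor control at C8 or loss of material. The fallback sets out from 14 and comes back at 16, and it gives up the allene altogether. Semi-hydrogenation of the alkyne (H2, Pd/CaCO3 poisoned with Pb(OAc)2, quinoline) would give tert-butyl{[(2E,4Z)-5-[(1S,4S,6R)-4-(tert-butyldimethylsilyloxy)-2,2,6-trimethyl-7-oxabicyclo[4.1.0]heptan-1-yl]-3-methylpenta-2,4-dien-1-yl]oxy}dimethylsilane F1. Catalytic pyridinium p-toluenesulfonate in CH2Cl2 at 0 °C would then open the allylic C6–O bond and let the C5 oxygen reclose on C8; this is the acid-induced vinyl oxirane to dihydrofuran ring expansion known for carotenoid 5,6-epoxides. It should give 16 together with its C8 epimer, tert-butyl{[(2S,6S,7aR)-2-[(2E)-4-(tert-butyldimethylsilyloxy)but-2-en-2-yl]-4,4,7a-trimethyl-2,4,5,6,7,7a-hexahydro-1-benzofuran-6-yl]oxy}dimethylsilane F2, to be separated by chromatography.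

Risk 2, step 11. Hydrocupration could engage the conjugated enyne in the wrong sense or over-reduce it, and anti delivery could leak to syn; the result would be poor regio- and stereocontrol in forming the allene. The fallback sets out from 14 and comes back at 15, and it changes the way hydride reaches C8. Under Pd2(dba)3, PBu3 and HCO2NH4 in THF, zerovalent palladium should ionise the propargylic C6–O bond from the face opposite oxygen to give an allenylpalladium alkoxide. Formate exchange, loss of CO2 and reductive elimination would then place hydride on C8 from the palladium side, the same anti outcome. This fallback makes no new compound (F0).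

Risk 3, step 14. Traces of HBr during halide formation could ionise the allylic bromide or the doubly allylic C8–O bond, with loss of configuration at C8 or elimination. The fallback sets out from 17 and comes back at 21, and it replaces the phosphonium salt by a sulfone. Mitsunobu thioetherification of the primary allylic alcohol (1-phenyl-1H-tetrazole-5-thiol, PPh3, diisopropyl azodicarboxylate, THF) would give (2R,6S,7aR)-4,4,7a-trimethyl-2-{(2E)-4-[(1-phenyl-1H-tetrazol-5-yl)sulfanyl]but-2-en-2-yl}-2,4,5,6,7,7a-hexahydro-1-benzofuran-6-ol F3. Oxidation with (NH4)6Mo7O24 and H2O2 in EtOH would give (2R,6S,7aR)-4,4,7a-trimethyl-2-{(2E)-4-[(1-phenyl-1H-tetrazol-5-yl)sulfonyl]but-2-en-2-yl}-2,4,5,6,7,7a-hexahydro-1-benzofuran-6-ol F4. Julia–Kocienski olefination of F4 with dialdehyde 20 (KN(SiMe3)2, THF, −78 °C) would then form C11=C12 and give 21.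

**Further compounds**

F1 | step 12 | tert-butyl{[(2E,4Z)-5-[(1S,4S,6R)-4-(tert-butyldimethylsilyloxy)-2,2,6-trimethyl-7-oxabicyclo[4.1.0]heptan-1-yl]-3-methylpenta-2,4-dien-1-yl]oxy}dimethylsilane | CC(=C\CO[Si](C)(C)C(C)(C)C)/C=C\[C@]12C(C)(C)C[C@H](O[Si](C)(C)C(C)(C)C)C[C@@]1(C)O2
F2 | step 12 | tert-butyl{[(2S,6S,7aR)-2-[(2E)-4-(tert-butyldimethylsilyloxy)but-2-en-2-yl]-4,4,7a-trimethyl-2,4,5,6,7,7a-hexahydro-1-benzofuran-6-yl]oxy}dimethylsilane | CC(=C\CO[Si](C)(C)C(C)(C)C)/[C@@H]1C=C2C(C)(C)C[C@H](O[Si](C)(C)C(C)(C)C)C[C@@]2(C)O1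
F0 | step 11 | none | none
F3 | step 14 | (2R,6S,7aR)-4,4,7a-trimethyl-2-{(2E)-4-[(1-phenyl-1H-tetrazol-5-yl)sulfanyl]but-2-en-2-yl}-2,4,5,6,7,7a-hexahydro-1-benzofuran-6-ol | CC(=C\CSc1nnnn1-c1ccccc1)/[C@H]1C=C2C(C)(C)C[C@H](O)C[C@@]2(C)O1
F4 | step 14 | (2R,6S,7aR)-4,4,7a-trimethyl-2-{(2E)-4-[(1-phenyl-1H-tetrazol-5-yl)sulfonyl]but-2-en-2-yl}-2,4,5,6,7,7a-hexahydro-1-benzofuran-6-ol | CC(=C\CS(=O)(=O)c1nnnn1-c1ccccc1)/[C@H]1C=C2C(C)(C)C[C@H](O)C[C@@]2(C)O1
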